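**Retrosynthetic overview**

1. The target (an ent-labdane, labdane numbering) is traced back to a ring A ketone that already carries the quaternary C10. The dienyl unit C12–C16 is attached last to C11 by hydroboration/B-alkyl Suzuki coupling of an exocyclic C9=C11 olefin, which also sets C9.
2. Ring B is closed by the C8–C9 bond in an intramolecular Heck reaction of a Z-β-iodoenone (C6 carbonyl, C7=C8, iodine on C8, silyloxymethyl C17) onto a vinyl group on C10, giving the 7,9(11)-dien-6-one.
3. Enabling feature: C8 is a vinylic carbon between the oxygenated C6 and C9, and C9 sits on the quaternary C10. An alkenylpalladium at C8 can therefore add to a C9=C11 vinyl group, and the only β-hydrogen of the resulting alkylpalladium is H9, so ring B must emerge with C7=C8 in place and an exocyclic C9=C11 methylene.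
4. The C6 carbonyl then controls C5 (equilibration to the trans ring fusion) and C6 (hydride from the face opposite the axial methyl groups). The iodoenone comes from the ring A aldehyde and a propargyl silyl ether (addition, trans-hydroalumination/iodination, oxidation).
5. C10 is set by Pd-catalysed decarboxylative asymmetric allylation of 2,2,6-trimethylcyclohexanone. Ring A is bought; ring B is formed in the key step.

Key step: step 10

Remark: labdane numbering (C1–C20; C17 on C8, C11–C16 on C9) is used for all intermediates.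
Assumption: (S)-t-BuPHOX gives the (S)-configured allyl ketone, as in the 2-alkyl-2-methylcyclohexanone series; should the sense be opposite, the (R)-ligand is used.

**Route**

Step 1
Reactants: 1 2,2,6-trimethylcyclohexan-1-one; 2 allyl chloroformate
Product: 4 allyl 2,6,6-trimethylcyclohex-1-en-1-yl carbonate, via lithium enolate 3 (not isolated)
Conditions: LiHMDS, THF, 0 °C; then 2, −78 °C to rt
Reagents that add atoms: none
Why: Deprotonation at the only enolizable α-carbon and O-acylation of the hindered tetrasubstituted lithium enolate by the chloroformate (enol carbonate formation); no stereocenter is formed.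

Step 2
Reactants: 4 allyl 2,6,6-trimethylcyclohex-1-en-1-yl carbonate
Product: 5 (S)-2-allyl-2,6,6-trimethylcyclohexan-1-one
Conditions: Pd2(dba)3 (2.5 mol %), (S)-t-BuPHOX (6 mol %), THF, 25 °C
Reagents that add atoms: none
Why: Pd-catalysed decarboxylative asymmetric allylic alkylation: ionization and loss of CO2 give an allylpalladium enolate pair, and C–C bond formation inside the chiral phosphinooxazoline pocket should set the quaternary C10 as (S).

Step 3
Reactants: 5 (S)-2-allyl-2,6,6-trimethylcyclohexan-1-one
Product: 6 (S)-2,6,6-trimethyl-2-[(E)-prop-1-en-1-yl]cyclohexan-1-one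
Conditions: RuHCl(CO)(PPh3)3 (5 mol %), toluene, 100 °C
Reagents that add atoms: none
Why: Ruthenium hydride-catalysed olefin isomerization (hydrometalation/β-hydride elimination) moves the double bond to the internal position next to the quaternary carbon, where it cannot migrate further; C10 is untouched.

Step 4
Reactants: 6 (S)-2,6,6-trimethyl-2-[(E)-prop-1-en-1-yl]cyclohexan-1-one
Product: 7 (S)-2-ethenyl-2,6,6-trimethylcyclohexan-1-one
Conditions: second-generation Hoveyda–Grubbs catalyst (5 mol %), ethylene (5 bar), toluene, 50 °C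
Reagents that add atoms: ethylene, C=C
Why: Ethenolysis (cross-metathesis with ethylene): the ruthenium methylidene adds with the metal at the less hindered CH(CH3) terminus, so cycloreversion should release the vinyl ketone and propene.

Step 5
Reactants: 7 (S)-2-ethenyl-2,6,6-trimethylcyclohexan-1-one
Product: 9 (4S)-4-ethenyl-4,8,8-trimethyl-1-oxaspiro[2.5]octane as both spiro epimers, via lithium chlorohydrin alkoxide 8 (not isolated)
Conditions: ICH2Cl, MeLi·LiBr, THF, −78 °C to rt
Reagents that add atoms: chloroiodomethane, ClCI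
Why: Addition of the small carbenoid chloromethyllithium to the hindered ketone and closure of the chlorohydrin alkoxide (Corey–Chaykovsky-type methylene transfer) should give the epoxide; the new C5 centre is uncontrolled, which is harmless because C5 is re-set by enolization in step 10.

Step 6
Reactants: 9 (4S)-4-ethenyl-4,8,8-trimethyl-1-oxaspiro[2.5]octane
Product: 10 (2S)-2-ethenyl-2,6,6-trimethylcyclohexane-1-carbaldehyde as both C1 epimers
Conditions: BF3·OEt2 (0.2 equiv), CH2Cl2, −78 °C
Reagents that add atoms: none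
Why: Meinwald rearrangement: Lewis acid opening at the tertiary C5–O bond and 1,2-hydride shift from the CH2O carbon should give the aldehyde (C6); C5 is formed as a mixture and stays epimerizable.

Step 7
Reactants: 10 (2S)-2-ethenyl-2,6,6-trimethylcyclohexane-1-carbaldehyde; 11 tert-butyldimethyl(prop-2-yn-1-yloxy)silane
Product: 13 4-[(tert-butyldimethylsilyl)oxy]-1-[(2S)-2-ethenyl-2,6,6-trimethylcyclohexyl]but-2-yn-1-ol as a diastereomer mixture, via lithium acetylide 12 (not isolated)
Conditions: 11, n-BuLi, THF, −78 °C; then 10, −78 to 0 °C; H2O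
Reagents that add atoms: none
Why: 1,2-Addition of a lithium acetylide to the aldehyde brings in C7, C8 and C17; the C6 carbinol configuration is irrelevant because C6 becomes a ketone in step 9.

Step 8
Reactants: 13 4-[(tert-butyldimethylsilyl)oxy]-1-[(2S)-2-ethenyl-2,6,6-trimethylcyclohexyl]but-2-yn-1-ol
Product: 15 (Z)-4-[(tert-butyldimethylsilyl)oxy]-1-[(2S)-2-ethenyl-2,6,6-trimethylcyclohexyl]-3-iodobut-2-en-1-ol, via cyclic alkenylalanate 14 (not isolated)
Conditions: Red-Al (NaAlH2(OCH2CH2OCH3)2), THF, 0 °C to rt; then I2, THF, −78 °C; H2O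
Reagents that add atoms: iodine, [I][I]
Why: Hydroxyl-directed trans-hydroalumination of the propargylic alcohol (hydride to C7, aluminium to C8 in a five-membered alanate) and iodinolysis with retention should give the Z-iodoalkene with iodine on C8 cis to C6, the geometry ring B requires.

Step 9
Reactants: 15 (Z)-4-[(tert-butyldimethylsilyl)oxy]-1-[(2S)-2-ethenyl-2,6,6-trimethylcyclohexyl]-3-iodobut-2-en-1-ol
Product: 16 (Z)-4-[(tert-butyldimethylsilyl)oxy]-1-[(2S)-2-ethenyl-2,6,6-trimethylcyclohexyl]-3-iodobut-2-en-1-one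
Conditions: Dess–Martin periodinane, CH2Cl2, 0 °C to rt
Reagents that add atoms: none
Why: Dess–Martin oxidation of the secondary allylic alcohol under near-neutral conditions should keep the Z-iodoalkene and the silyl ether intact and make C5 epimerizable.

Step 10
Reactants: 16 (Z)-4-[(tert-butyldimethylsilyl)oxy]-1-[(2S)-2-ethenyl-2,6,6-trimethylcyclohexyl]-3-iodobut-2-en-1-one
Product: 17 (5R,10R)-17-[(tert-butyldimethylsilyl)oxy]-12,13,14,15,16-pentanorlabda-7,9(11)-dien-6-one
Conditions: Pd(OAc)2 (10 mol %), PPh3 (20 mol %), K2CO3, n-Bu4NCl, DMF, 70 °C; then DBU (0.2 equiv), 70 °C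
Reagents that add atoms: none
Why: Intramolecular Mizoroki–Heck reaction: zerovalent palladium inserts into the C8–I bond of the Z-β-iodoenone, the alkenylpalladium adds syn across the C9=C11 vinyl group, and β-hydride elimination of H9, the only β-hydrogen because C10 is quaternary, releases the exocyclic C9=C11 olefin. The closest known reaction type is the 6-exo-trig Heck cyclization of alkenyl halides onto tethered 1-alkenes that gives 1,3-dienes with an exocyclic methylene group. Ring B (C5–C6–C7–C8–C9–C10) closes in the 6-exo-trig mode by the C8–C9 bond. No stereocenter is created at C9 here; C10 is carried from 7, and C5, which is α to the C6 ketone, should settle under the basic conditions to the trans ring fusion (H5 anti to the C10 methyl), in which both ring B bonds are equatorial on ring A. The step needs C9 over C11 regioselectivity (6-exo against 7-endo), which the short tether secures, and a single direction of β-hydride elimination, which the quaternary C10 and the sp2 C8 secure; for the same reason the dienone cannot aromatize, and its s-trans diene cannot dimerize by cycloaddition.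

Step 11
Reactants: 18 prop-2-yn-1-ol
Product: 20 (E)-3-iodo-2-methylprop-2-en-1-ol, via alkenylalane 19 (not isolated)
Conditions: Me3Al, Cp2ZrCl2 (25 mol %), CH2Cl2, 0 °C to rt; then I2, THF, −30 °C; H2O
Reagents that add atoms: trimethylaluminium, C[Al](C)C; iodine, [I][I]
Why: Negishi zirconium-catalysed carboalumination adds CH3 and Al syn across the alkyne with aluminium at the terminal carbon, and iodinolysis with retention should fix the E trisubstituted olefin (C12=C13 with C16).

Step 12
Reactants: 20 (E)-3-iodo-2-methylprop-2-en-1-ol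
Product: 21 (E)-3-iodo-2-methylprop-2-enal
Conditions: MnO2, CH2Cl2, rt
Reagents that add atoms: none
Why: MnO2 oxidation of a primary allylic alcohol to the enal should leave the alkenyl iodide and the olefin geometry untouched.

Step 13
Reactants: 21 (E)-3-iodo-2-methylprop-2-enal
Product: 22 (E)-1-iodo-2-methylbuta-1,3-diene
Conditions: Ph3PCH3Br, KHMDS, THF, 0 °C; then 21, −78 to 0 °C
Reagents that add atoms: methyltriphenylphosphonium bromide (as its ylide), C[P+](c1ccccc1)(c1ccccc1)c1ccccc1.[Br-]
Why: Wittig methylenation of the enal with the non-stabilized ylide should give the 1,3-diene (C14=C15) without involving the E-iodoalkene; the volatile product is used as a solution.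

Step 14
Reactants: 17 (5R,10R)-17-[(tert-butyldimethylsilyl)oxy]-12,13,14,15,16-pentanorlabda-7,9(11)-dien-6-one
Product: 23 (5R,6S,10R)-17-[(tert-butyldimethylsilyl)oxy]-12,13,14,15,16-pentanorlabda-7,9(11)-dien-6-ol
Conditions: NaBH4, CeCl3·7H2O, MeOH, −78 to −20 °C
Reagents that add atoms: none
Why: Luche 1,2-reduction: hydride should attack the C6 carbonyl from the face opposite the axial methyl groups on C10 and C4, placing the 6-hydroxyl cis to the C10 methyl (6S).

Step 15
Reactants: 23 (5R,6S,10R)-17-[(tert-butyldimethylsilyl)oxy]-12,13,14,15,16-pentanorlabda-7,9(11)-dien-6-ol; 22 (E)-1-iodo-2-methylbuta-1,3-diene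
Product: 25 (5R,6S,9S,10S,12E)-17-[(tert-butyldimethylsilyl)oxy]labda-7,12,14-trien-6-ol, via B-alkyl-9-BBN borane 24 (not isolated)
Conditions: 9-BBN (2.2 equiv), THF, 0 °C to rt; then 22, PdCl2(dppf) (5 mol %), 3 M aq. NaOH, THF/DMF, 50 °C
Reagents that add atoms: none
Why: Hydroboration of the exocyclic 1,1-disubstituted olefin puts boron on C11 and delivers hydrogen to C9 syn from the face opposite the axial C10 methyl (9S), and the B-alkyl Suzuki–Miyaura coupling with the E-alkenyl iodide proceeds with retention to give the 12E diene.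

Step 16
Reactants: 25 (5R,6S,9S,10S,12E)-17-[(tert-butyldimethylsilyl)oxy]labda-7,12,14-trien-6-ol
Product: 26 (5R,6S,9S,10S,12E)-labda-7,12,14-triene-6,17-diol
Conditions: TBAF, THF, 0 °C to rt
Reagents that add atoms: none
Why: Fluoride-induced cleavage of the primary silyl ether; no stereocenter is affected.

Step 17
Reactants: 26 (5R,6S,9S,10S,12E)-labda-7,12,14-triene-6,17-diol
Product: 27 (5R,6S,9S,10S,12E)-labda-7,12,14-triene-6,17-diyl diacetate (CNP0292756.1)
Conditions: Ac2O, pyridine, DMAP (10 mol %), CH2Cl2, rt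
Reagents that add atoms: acetic anhydride, CC(=O)OC(C)=O
Why: DMAP-catalysed acetylation should esterify both the primary allylic C17 hydroxyl and the hindered axial C6 hydroxyl.

**Compound list**

1 | 2,2,6-trimethylcyclohexan-1-one (racemic) | CC1CCCC(C)(C)C1=O | starting material
2 | allyl chloroformate | C=CCOC(Cl)=O | starting material
3 | lithium 2,6,6-trimethylcyclohex-1-en-1-olate | [Li]OC1=C(C)CCCC1(C)C | intermediate
4 | allyl 2,6,6-trimethylcyclohex-1-en-1-yl carbonate | C=CCOC(=O)OC1=C(C)CCCC1(C)C | intermediate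
5 | (S)-2-allyl-2,6,6-trimethylcyclohexan-1-one | C=CC[C@]1(C)CCCC(C)(C)C1=O | intermediate
6 | (S)-2,6,6-trimethyl-2-[(E)-prop-1-en-1-yl]cyclohexan-1-one | C/C=C/[C@]1(C)CCCC(C)(C)C1=O | intermediate
7 | (S)-2-ethenyl-2,6,6-trimethylcyclohexan-1-one | C=C[C@]1(C)CCCC(C)(C)C1=O | intermediate
8 | lithium (2S)-1-(chloromethyl)-2-ethenyl-2,6,6-trimethylcyclohexan-1-olate (both C1 epimers) | C=C[C@]1(C)CCCC(C)(C)C1(CCl)O[Li] | intermediate
9 | (4S)-4-ethenyl-4,8,8-trimethyl-1-oxaspiro[2.5]octane (both spiro epimers) | C=C[C@]1(C)CCCC(C)(C)C12CO2 | intermediate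
10 | (2S)-2-ethenyl-2,6,6-trimethylcyclohexane-1-carbaldehyde (both C1 epimers) | C=C[C@]1(C)CCCC(C)(C)C1C=O | intermediate
11 | tert-butyldimethyl(prop-2-yn-1-yloxy)silane | C#CCO[Si](C)(C)C(C)(C)C | starting material
12 | lithium acetylide of 11 | [Li]C#CCO[Si](C)(C)C(C)(C)C | intermediate
13 | 4-[(tert-butyldimethylsilyl)oxy]-1-[(2S)-2-ethenyl-2,6,6-trimethylcyclohexyl]but-2-yn-1-ol (mixture at C5 and C6) | C=C[C@]1(C)CCCC(C)(C)C1C(O)C#CCO[Si](C)(C)C(C)(C)C | intermediate
14 | sodium bis(2-methoxyethoxy)alanate chelate of 13 (five-membered O–Al–C8 ring) | [Na+].C=C[C@]1(C)CCCC(C)(C)C1C2O[Al-](OCCOC)(OCCOC)C(CO[Si](C)(C)C(C)(C)C)=C2 | intermediate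
15 | (Z)-4-[(tert-butyldimethylsilyl)oxy]-1-[(2S)-2-ethenyl-2,6,6-trimethylcyclohexyl]-3-iodobut-2-en-1-ol (mixture at C5 and C6) | C=C[C@]1(C)CCCC(C)(C)C1C(O)/C=C(\I)CO[Si](C)(C)C(C)(C)C | intermediate
16 | (Z)-4-[(tert-butyldimethylsilyl)oxy]-1-[(2S)-2-ethenyl-2,6,6-trimethylcyclohexyl]-3-iodobut-2-en-1-one (both C5 epimers) | C=C[C@]1(C)CCCC(C)(C)C1C(=O)/C=C(\I)CO[Si](C)(C)C(C)(C)C | intermediate
17 | (5R,10R)-17-[(tert-butyldimethylsilyl)oxy]-12,13,14,15,16-pentanorlabda-7,9(11)-dien-6-one (trans-fused, H5 anti to the C10 methyl) | C=C1C(CO[Si](C)(C)C(C)(C)C)=CC(=O)[C@@H]2C(C)(C)CCC[C@@]12C | intermediate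
18 | prop-2-yn-1-ol | C#CCO | starting material
19 | (E)-alkenylalane from carboalumination of 18 | C[Al](C)OC/C(C)=C/[Al](C)C | intermediate
20 | (E)-3-iodo-2-methylprop-2-en-1-ol | OC/C(C)=C/I | intermediate
21 | (E)-3-iodo-2-methylprop-2-enal | O=C/C(C)=C/I | intermediate
22 | (E)-1-iodo-2-methylbuta-1,3-diene | C=C/C(C)=C/I | intermediate
23 | (5R,6S,10R)-17-[(tert-butyldimethylsilyl)oxy]-12,13,14,15,16-pentanorlabda-7,9(11)-dien-6-ol (6-OH cis to the C10 methyl) | C=C1C(CO[Si](C)(C)C(C)(C)C)=C[C@H](O)[C@@H]2C(C)(C)CCC[C@@]12C | intermediate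
24 | C11 B-alkyl-9-BBN borane of 23 (6-O-borinate) | B1(C2CCCC1CCC2)C[C@@H]3C(CO[Si](C)(C)C(C)(C)C)=C[C@H](OB4C5CCCC4CCC5)[C@@H]6C(C)(C)CCC[C@@]36C | intermediate
25 | (5R,6S,9S,10S,12E)-17-[(tert-butyldimethylsilyl)oxy]labda-7,12,14-trien-6-ol | C=C/C(C)=C/C[C@@H]1C(CO[Si](C)(C)C(C)(C)C)=C[C@H](O)[C@@H]2C(C)(C)CCC[C@@]12C | intermediate
26 | (5R,6S,9S,10S,12E)-labda-7,12,14-triene-6,17-diol | C=C/C(C)=C/C[C@@H]1C(CO)=C[C@H](O)[C@@H]2C(C)(C)CCC[C@@]12C | intermediate
27 | (5R,6S,9S,10S,12E)-labda-7,12,14-triene-6,17-diyl diacetate | C=C/C(C)=C/C[C@@H]1C(COC(C)=O)=C[C@H](OC(C)=O)[C@@H]2C(C)(C)CCC[C@@]12C | target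

**Step count and risks**

Total step count: 17. Longest linear sequence: 14 (steps 1–10 and 14–17); the dienyl iodide 22 is made in three steps (11–13).

Steps most likely to fail:

Step 10. The migratory insertion must form a bond at the vinyl carbon next to the quaternary C10. If it is slow, protodehalogenation of the alkenylpalladium, 7-endo insertion or base-induced decomposition of the β-iodoenone may take over. The fallback sets out from 16 and comes back at 25; it makes the same C8–C9 bond by a tin hydride-mediated radical conjugate cyclization. Ozonolysis of the vinyl group of 16 (O3, CH2Cl2/MeOH, −78 °C, then Me2S; the electron-poor iodoenone olefin should react more slowly) gives the formyl iodoenone F1. Wittig reaction with Ph3P=CHCHO (toluene, 80 °C) gives the (E)-enal F2. Bu3SnH and AIBN (benzene, 80 °C, slow addition) generate the C8 alkenyl radical, which adds 6-exo-trig to C9 of the enal; after brief treatment with Et3N to settle C5 this gives the keto aldehyde F3, with C9 set by the pseudo-equatorial acceptor chain in the chair-like transition state. Wittig reaction with Ph3P=C(CH3)CHO (benzene, 80 °C) gives the (E)-2-methyl enal F4, methylenation with Ph3P=CH2 (THF, −78 to 0 °C) gives the dienyl enone F5, and Luche reduction (NaBH4, CeCl3·7H2O, MeOH, −78 °C) gives 25.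

Step 6. At the tertiary C5 cation a 1,2-shift of methyl or vinyl from C4 or C10, or capture of the cation by the vinyl group, may compete with the hydride shift; the carbenoid addition of step 5 to the doubly α-quaternary ketone may also be slow. The fallback sets out from 7 and comes back at 10; it is a Peterson-type methoxymethylenation. (Methoxymethyl)trimethylsilane is lithiated (s-BuLi, THF, −78 to −25 °C) and added to 7 to give the β-hydroxysilane F6. KH (THF, 0 °C to rt) induces elimination to the enol ether F7. Aqueous oxalic acid (THF, rt) hydrolyses F7 to 10 by protonation at C5, which passes through an oxocarbenium ion at C6 and not through a carbocation at C5.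

Step 4. Metathesis at an olefin whose allylic carbon is quaternary is slow; non-productive exchange and catalyst decomposition may leave 6 unchanged. The fallback sets out from 6 and comes back at 7. Ozonolysis (O3, CH2Cl2, −78 °C, then Me2S) gives the keto aldehyde F8, and Wittig methylenation (Ph3P=CH2, THF, −78 to 0 °C) of the aldehyde, which is far less hindered than the ketone, gives 7.

**Further compounds**

F1 | step 10 | (1R)-2-[(Z)-4-[(tert-butyldimethylsilyl)oxy]-3-iodobut-2-enoyl]-1,3,3-trimethylcyclohexane-1-carbaldehyde (both C2 epimers) | O=C[C@]1(C)CCCC(C)(C)C1C(=O)/C=C(\I)CO[Si](C)(C)C(C)(C)C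
F2 | step 10 | (E)-3-[(1S)-2-[(Z)-4-[(tert-butyldimethylsilyl)oxy]-3-iodobut-2-enoyl]-1,3,3-trimethylcyclohexyl]prop-2-enal (both C2 epimers) | O=C/C=C/[C@]1(C)CCCC(C)(C)C1C(=O)/C=C(\I)CO[Si](C)(C)C(C)(C)C
F3 | step 10 | (5R,9S,10S)-17-[(tert-butyldimethylsilyl)oxy]-6-oxo-13,14,15,16-tetranorlabd-7-en-12-al | O=CC[C@@H]1C(CO[Si](C)(C)C(C)(C)C)=CC(=O)[C@@H]2C(C)(C)CCC[C@@]12C
F4 | step 10 | (5R,9S,10S,12E)-17-[(tert-butyldimethylsilyl)oxy]-6-oxo-15-norlabda-7,12-dien-14-al | O=C/C(C)=C/C[C@@H]1C(CO[Si](C)(C)C(C)(C)C)=CC(=O)[C@@H]2C(C)(C)CCC[C@@]12C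
F5 | step 10 | (5R,9S,10S,12E)-17-[(tert-butyldimethylsilyl)oxy]labda-7,12,14-trien-6-one | C=C/C(C)=C/C[C@@H]1C(CO[Si](C)(C)C(C)(C)C)=CC(=O)[C@@H]2C(C)(C)CCC[C@@]12C
F6 | step 6 | (2S)-2-ethenyl-1-[methoxy(trimethylsilyl)methyl]-2,6,6-trimethylcyclohexan-1-ol (diastereomer mixture) | C=C[C@]1(C)CCCC(C)(C)C1(O)C(OC)[Si](C)(C)C
F7 | step 6 | (1S)-1-ethenyl-2-(methoxymethylidene)-1,3,3-trimethylcyclohexane (E/Z mixture) | C=C[C@]1(C)CCCC(C)(C)C1=COC
F8 | step 4 | (S)-1,3,3-trimethyl-2-oxocyclohexane-1-carbaldehyde | O=C[C@]1(C)CCCC(C)(C)C1=O
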